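# Proposed total synthesis of CNP0405270.2

## Analysis of the target

The target is a triterpenoid–sesquiterpenoid ether: an aromatic dinor-friedelane (rings A–E, with arene ring A carrying the C4 methyl, a C6 ketone conjugated to C7=C8, and a C21 ketone) joined to a guaia-3′,11′-diene through a 1,4-benzodioxane. The dioxane oxygens link arene C2 to the allylic ring-fusion carbon C5′ and arene C3 to the ring-fusion carbon C1′, so that the dioxane, the cyclopentene and the cycloheptane share the C1′–C5′ bond as a propellane. The triterpenoid part holds four quaternary stereocentres (C9 β-methyl, C13 α-methyl, C14 β-methyl, C17 β-methyl) and two tertiary ones (C18 β-H, C20 β-methyl); C9, C13 and C14 are contiguous, the C9 and C14 methyls are syn-diaxial on ring C, and rings D and E are cis-fused. In the guaiane the two ether oxygens are necessarily cis and lie on the face of the C10′ methyl and the C7′ isopropenyl group. Sensitive groups are the two tertiary alkyl aryl ethers (one of them allylic), the isopropenyl group, the aryl enone and C20, which can epimerise next to the C21 ketone. The hardest single bond is C14–CH3, because both faces of C14 are flanked by axial methyl groups (C13 on α, C9 on β); the second difficulty is that both ether carbons are tertiary, so that a catechol cannot be O-alkylated there. The strategy rests on C15 of ring D, the carbon next to C14: a β-hydroxyl there, allylic to a C8=C14 alkene, can hold a one-carbon tether that reaches only the β face of C14.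

## Retrosynthetic reasoning

**Dioxane (58 ← 57 ← 55 ← 39 + 54).** The two aryl–oxygen bonds are cut, not the alkyl–oxygen bonds, because C1′ and C5′ are tertiary. Both oxygens therefore stay on the guaiane as a cis-diol with one oxygen silylated (54), and the arene carries fluorine at C2 and C3 as latent ether positions. The C6 ketone of 39 is para to C2, so the C2 fluorine is displaced first and intermolecularly by the free C5′ alkoxide of 54 (55). The C3 fluorine is then displaced intramolecularly by the C1′ oxygen (57). The C21 ketone stays masked as a dioxolane until the last step (58). The stereochemistry of the propellane is fixed entirely in 54.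

**Ring B oxidation level (39 ← 37 ← 36).** The C7=C8 alkene and the C6 carbonyl are introduced late, by dehydrogenation of aryl ketone 37 and benzylic oxidation of 36. Until then the arene fluorines are not activated and survive bases and nucleophiles.

**Removal of the tether (36 ← 35 ← 34 ← 33).** The C15 oxygen has done its work once C14 carries carbon. The C–Si bond of 33 is cleaved to the methyl group (34) and the hydroxyl is removed by radical deoxygenation through xanthate 35.

**Key disconnection (33 ← 32).** The C14–CH2 bond is cut back to a silicon-tethered primary radical that adds 5-exo to C14 of the C8=C14 alkene. This replaces an intermolecular attack on the most hindered carbon of the molecule by a ring closure whose face is dictated by the C15 oxygen.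

**Tether and carbinol (32 ← 30 + 31; 30 ← 29).** The tether comes from chlorosilane 31 and the 15β-alcohol 30. The alcohol is made from enone 29 by a reagent-controlled reduction, because both faces of C15 carry 1,3-related substituents and the substrate's own bias cannot be predicted with confidence.

**Ring C (29 ← 27).** The C8=C14 bond is cut by an aldol condensation between the C8 ketone and C14 of the C15 ketone in 27. No other enolate–carbonyl pair can form a six-membered ring.

**Fragment union (27 ← 9 + 26).** The C9–C11 bond is cut to the benzylic enolate of tetralone 9 and primary iodide 26. C9 is made quaternary under control of a chiral phase-transfer catalyst.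

**Tetralone (9 ← 7 ← 5 ← 4 ← 3 ← 1 + 2).** The 2-tetralone is reached by carbonyl transposition from 1-tetralone 5, which comes from arylbutanoic acid 4 by acylation at the only free ortho position.

**Ring D/E iodide (26 ← 25 ← 23 ← 21 ← 19 ← 18 ← 17 ← 15 ← 14 ← 12 ← 10 + 11).** The C13 quaternary centre is set last in the fragment, by conjugate addition of a vinyl group to enone 21 from the convex face of the cis-fused bicycle. The C20 methyl is set by enolate methylation (18). Absolute configuration comes from one step: meso diketone 15 is desymmetrised by enantiotopic deprotonation (17). 15 arises by an intramolecular Michael addition of 14, itself made by alkylation of vinylogous ester 10 with 11 and carbonyl transposition.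

**Guaiane diol (54 ← 53 ← 52 ← 51 ← 50 ← 49 ← 48 ← 46 ← 44 ← 42 ← 41 ← 40).** Ring-closing metathesis of 53 makes the cyclopentene. The C5′ carbinol comes from addition to ketone 52 anti to the silyloxy group, the C1′ carbinol from addition to ketone 49 anti to the C10′ methyl. C10′ is set by ligand-controlled conjugate reduction of cycloheptenone 44, the one-carbon ring expansion product of (R)-carvone 40.

## Alternatives that were turned down

**Alternative 1:** ring A is disconnected at C1–C10 and C4–C5. A guaiane-fused 2-methylidene-3-ethylidene-1,4-dioxane A2 would add as the diene across C5=C10 of the ring B cyclohexadienone A3 to give the tetrahydro-arene A1, which would then be dehydrogenated twice.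
- For it: both dioxane oxygens sit on sp2 carbons of the diene from the start, so no aryl ether at a tertiary carbon has to be made. On that point it is stronger than the chosen route, which must close the dioxane by two substitutions on the arene (steps 37 and 38).
- Against it: A2 is a doubly enol-etherified 1,2-diketone on two tertiary carbinol carbons and should be acid-labile. Its two termini differ only by one methyl group, so there is little to control which end bonds to C10 and which to C5. The aromatisation needs an oxidant in the presence of the guaiane alkenes and allylic ethers. Above all, A3 already contains rings B–E with C9, C13, C14 and C17 in place, so the C14 problem stays unsolved and no steps are saved.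
- In its place the chosen strategy offers a defined answer to C14 and an arene that is present from the first step, which makes the benzylic enolate chemistry of the fragment union possible.

**Alternative 2:** C13–C18, C8–C14 and C9–C10 are cut together. Ionisation at the allylic carbon C18 in ring E would start a cation–olefin cascade in which the tetrasubstituted C13=C14 alkene, the C8=C9 alkene and arene carbon C10 are engaged in turn, giving A4.
- For it: in step count this is clearly superior. Three rings and the C9, C13 and C14 centres, with the C14 methyl already on the alkene, come from one operation.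
- Against it: the first bond must form between C18, next to quaternary C17, and a tetrasubstituted alkene, producing two new adjacent quaternary carbons. The anti/syn pattern of the C13, C14 and C9 methyls then depends on two alkene geometries and one folding mode. The tertiary cations at C14 and C9 can lose a proton or shift a methyl group before the next ring closes. The terminating arene must be electron-rich, which leads back to a catechol that cannot be alkylated at C1′ and C5′.
- The chosen strategy is longer, but sets each quaternary centre in its own step and fixes the C14 face by a tether.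

**Alternative 3:** C13–C14 is cut as a [3,3] shift. With carboxyl C12 esterified to the C7 allylic oxygen, which makes a ten-membered ring, an Ireland–Claisen rearrangement across C8=C14 would form C13–C14, move the alkene to C7=C8 and contract the ring to carbocyclic ring D, giving acid A5.
- For it: a sigmatropic shift is among the most dependable ways to join two fully substituted carbons, and it delivers the C7=C8 alkene of the target directly. On that point it is stronger than the chosen route, which needs step 25 for the same alkene.
- Against it: the ten-membered ring must first be closed at a hindered secondary allylic oxygen. The enolate carbon C13 is fully substituted and must react through one transannular geometry. The alkene partner must already be tetrasubstituted with the C14 methyl. A5 still has ring C open, with a vinyl group on C9 and a carboxyl at C12, so further steps and the loss of one carbon are needed.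
- The chosen strategy closes ring C by a simple aldol condensation; it pays with six plain steps (18 to 23) for the C14 methyl.

Key step: step 20

## Route

Remark on numbering: triterpenoid carbons are numbered as in friedelane (arene C1–C5 and C10; methyls on C4, C9, C13, C14, C17, C20). The ring D/E fragment uses the same numbers (ring D: C13–C18; ring E: C17–C22). Guaiane carbons carry a prime. α and β refer to the usual triterpenoid drawing.

Assumption 1: 6-bromo-2,3-difluorotoluene (1) and the zinc reagent 2 are taken to be catalogue compounds.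

Assumption 2: the sense of induction of the chiral lithium amide (step 9), the cinchona salt (step 16), the oxazaborolidine (step 18) and the copper hydride ligand (step 29) is taken by analogy with simpler ketones; if it proves opposite, the enantiomeric or pseudoenantiomeric reagent is used.

### Fragment 1: tetralone 9

Step 1
Reactants: 1 6-bromo-2,3-difluorotoluene; 2 (4-ethoxy-4-oxobutyl)zinc bromide
Product: 3 ethyl 4-(3,4-difluoro-2-methylphenyl)butanoate
Conditions: PdCl2(dppf) (3 mol%), THF, 60 °C
Reagents that add atoms: none
Why: Negishi coupling of an aryl bromide with a primary alkylzinc halide; the ester is tolerated and the C–F bonds are inert to zerovalent palladium under these conditions.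

Step 2
Reactants: 3 ethyl 4-(3,4-difluoro-2-methylphenyl)butanoate
Product: 4 4-(3,4-difluoro-2-methylphenyl)butanoic acid
Conditions: LiOH, THF/H2O, 25 °C; then aq. HCl
Reagents that add atoms: lithium hydroxide, [Li+].[OH-]
Why: Ester saponification.

Step 3
Reactants: 4 4-(3,4-difluoro-2-methylphenyl)butanoic acid
Product: 5 6,7-difluoro-5-methyl-3,4-dihydronaphthalen-1(2H)-one
Conditions: P2O5/MeSO3H, 60 °C
Reagents that add atoms: none
Why: Intramolecular Friedel–Crafts acylation; only one ortho position is free and it is para to a fluorine, so a single tetralone should form.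

Step 4
Reactants: 5 6,7-difluoro-5-methyl-3,4-dihydronaphthalen-1(2H)-one
Product: 7 6,7-difluoro-4,8-dimethyl-1,2-dihydronaphthalene, via tertiary carbinol 6 (not isolated)
Conditions: MeMgBr, THF, 0 °C; then TsOH (cat.), toluene, 110 °C
Reagents that add atoms: methylmagnesium bromide, C[Mg]Br
Why: Grignard addition, then acid-catalysed dehydration of the benzylic tertiary alcohol to the conjugated alkene; this methyl becomes the C9 methyl.

Step 5
Reactants: 7 6,7-difluoro-4,8-dimethyl-1,2-dihydronaphthalene
Product: 9 6,7-difluoro-1,5-dimethyl-3,4-dihydronaphthalen-2(1H)-one (racemic), via epoxide 8 (not isolated)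
Conditions: mCPBA, NaHCO3, CH2Cl2, 0 °C; then BF3·OEt2, −78 to 0 °C
Reagents that add atoms: 3-chloroperbenzoic acid, OOC(=O)c1cccc(Cl)c1
Why: Epoxidation and Meinwald rearrangement; the epoxide opens at the tertiary benzylic carbon and a hydride shift gives the 1-methyl-2-tetralone. The C9 centre is still enolisable and is fixed only in step 16.

### Fragment 2: ring D/E iodide 26

Step 6
Reactants: 10 3-ethoxycyclohex-2-en-1-one; 11 2-(2-bromoethyl)-2-methyl-1,3-dioxolane
Product: 12 3-ethoxy-6-[2-(2-methyl-1,3-dioxolan-2-yl)ethyl]cyclohex-2-en-1-one (racemic)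
Conditions: LiN(iPr)2, THF, −78 °C; then 11, NaI (cat.), DMPU, −78 to 0 °C
Reagents that add atoms: none
Why: Stork–Danheiser α′-alkylation of a vinylogous ester; kinetic deprotonation occurs only at C6 of the cyclohexenone, the future C18.

Step 7
Reactants: 12 3-ethoxy-6-[2-(2-methyl-1,3-dioxolan-2-yl)ethyl]cyclohex-2-en-1-one
Product: 14 3-methyl-4-(3-oxobutyl)cyclohex-2-en-1-one (racemic), via tertiary carbinol 13 (not isolated)
Conditions: MeLi, THF, −78 to 0 °C; then 2 M aq. HCl, 25 °C
Reagents that add atoms: methyllithium, [Li]C; water, O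
Why: Stork–Danheiser transposition: addition to the vinylogous ester carbonyl and acidic hydrolysis give the β-methyl enone, and the same acid frees the side-chain ketone. The new methyl is the C17 methyl.

Step 8
Reactants: 14 3-methyl-4-(3-oxobutyl)cyclohex-2-en-1-one
Product: 15 cis-8a-methyl-4,4a,5,6,8,8a-hexahydronaphthalene-2,7(1H,3H)-dione (meso; C15 and C21 ketones; 17β-methyl; 18β-H)
Conditions: KOtBu (0.2 equiv), tBuOH, 25 °C
Reagents that add atoms: none
Why: Intramolecular Michael addition of the methyl ketone enolate (C22) to the enone β-carbon C17, closing ring E 6-exo; the tether on C18 can reach C17 only from its own face, so the fusion is cis. The product has a mirror plane through C17 and C18, which erases the racemic centre of 14.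

Step 9
Reactants: 15 cis-8a-methyl-4,4a,5,6,8,8a-hexahydronaphthalene-2,7(1H,3H)-dione
Product: 17 ring D/E enedione (C13=C14–C15=O enone; C21 ketone; 17β-methyl; 18β-H), via trimethylsilyl enol ether 16 (not isolated)
Conditions: lithium (S,S)-bis(1-phenylethyl)amide, LiCl, Me3SiCl, THF, −100 °C; then Pd(OAc)2, MeCN, 25 °C
Reagents that add atoms: none
Why: Enantiotopic deprotonation of a meso ketone by a chiral lithium amide with in situ silylation, then Saegusa–Ito dehydrogenation. The base removes a proton from the less hindered α-methylene (the future C14) of one ring only, which sets the absolute configuration of C17 and C18 and defines that ring as ring D.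

Step 10
Reactants: 17 ring D/E enedione
Product: 18 20β-methyl ring D/E enedione
Conditions: LiN(iPr)2 (1.05 equiv), THF, −78 °C; then MeI, DMPU, −78 to −40 °C
Reagents that add atoms: iodomethane, CI
Why: Kinetic enolate methylation; the saturated ketone is deprotonated at C20, its only unhindered α-methylene (C22 and the enone α′-carbon C16 are neopentyl), and the electrophile should enter from the convex β face, anti to the ring D carbon on C18.

Step 11
Reactants: 18 20β-methyl ring D/E enedione
Product: 19 21,21-ethylenedioxy-20β-methyl ring D/E enone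
Conditions: (Me3SiOCH2)2, Me3SiOTf (cat.), CH2Cl2, −78 to −20 °C
Reagents that add atoms: 1,2-bis(trimethylsilyloxy)ethane, C[Si](C)(C)OCCO[Si](C)(C)C
Why: Noyori ketalisation; the saturated ketone reacts before the conjugated one, and the aprotic low-temperature conditions should spare the C20 centre.

Step 12
Reactants: 19 21,21-ethylenedioxy-20β-methyl ring D/E enone
Product: 21 13-methyl ring D/E enone (C13(CH3)=C14–C15=O; 21-ketal), via trimethylsilyl enol ether 20 (not isolated)
Conditions: Me2CuLi, Me3SiCl, THF, −78 °C; then Pd(OAc)2, MeCN, 25 °C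
Reagents that add atoms: lithium dimethylcuprate, [Li+].C[Cu-]C
Why: Cuprate conjugate addition trapped as the silyl enol ether, then Saegusa–Ito dehydrogenation toward C13; the transient C13 stereocentre is removed again.

Step 13
Reactants: 21 13-methyl ring D/E enone
Product: 23 13α-methyl-13β-vinyl ring D/E ketone (C15 ketone; 21-ketal), via trimethylsilyl enol ether 22 (not isolated)
Conditions: CH2=CHMgBr, CuBr·SMe2 (20 mol%), Me3SiCl, THF/DMPU, −78 to −30 °C; then K2CO3, MeOH
Reagents that add atoms: vinylmagnesium bromide, C=C[Mg]Br
Why: Copper-catalysed conjugate addition accelerated by the chlorosilane. In the preferred conformer (C20 methyl equatorial) the ring E carbon C22 is axial on the α face of ring D, so the vinyl group should enter from the convex β face and leave the methyl α.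

Step 14
Reactants: 23 13α-methyl-13β-vinyl ring D/E ketone
Product: 25 13β-(2-hydroxyethyl)-13α-methyl ring D/E ketone, via alkylborane 24 (not isolated)
Conditions: 9-borabicyclo[3.3.1]nonane (9-BBN), THF, 0 to 25 °C; then NaOH, H2O2
Reagents that add atoms: hydrogen peroxide, OO
Why: Anti-Markovnikov hydroboration–oxidation; 9-BBN adds to a terminal vinyl group much faster than it reduces a ketone flanked by two hindered methylenes.

Step 15
Reactants: 25 13β-(2-hydroxyethyl)-13α-methyl ring D/E ketone
Product: 26 13β-(2-iodoethyl)-13α-methyl ring D/E ketone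
Conditions: I2, PPh3, imidazole, CH2Cl2, 0 °C
Reagents that add atoms: iodine, II
Why: Appel-type conversion of a primary alcohol into the iodide; ketone and ketal are unaffected.

### Assembly and key step

Step 16
Reactants: 9 6,7-difluoro-1,5-dimethyl-3,4-dihydronaphthalen-2(1H)-one; 26 13β-(2-iodoethyl)-13α-methyl ring D/E ketone
Product: 27 (9S)-8,15-diketone (seco-ring C; C9 quaternary)
Conditions: N-[4-(trifluoromethyl)benzyl]cinchoninium bromide (10 mol%), 50% aq. KOH, toluene, 0 °C, under argon
Reagents that add atoms: none
Why: Asymmetric phase-transfer alkylation of a 1-methyl-2-tetralone with an unactivated primary halide. Only the benzylic α-proton is acidic enough for hydroxide, both enantiomers of 9 pass through the same enolate, and the catalyst decides the face. With enantiopure 26 the minor C9 epimer is a separable diastereomer.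

Step 17
Reactants: 27 (9S)-8,15-diketone
Product: 29 pentacyclic 8(14)-en-15-one, via aldol adduct 28 (not isolated)
Conditions: KOtBu, tBuOH, 70 °C
Reagents that add atoms: none
Why: Intramolecular aldol condensation; attack of C14 on the C8 ketone is the only combination that closes a six-membered ring, and dehydration gives the conjugated tetrasubstituted enone. The unactivated aryl fluorides are inert to alkoxide at this temperature.

Step 18
Reactants: 29 pentacyclic 8(14)-en-15-one
Product: 30 pentacyclic 8(14)-en-15β-ol
Conditions: (S)-2-methyl-CBS-oxazaborolidine [(3aS)-1-methyl-3,3-diphenyltetrahydro-1H,3H-pyrrolo[1,2-c][1,3,2]oxazaborole] (20 mol%), BH3·THF, THF, −20 °C; then aq. NH4Cl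
Reagents that add atoms: none
Why: Corey–Bakshi–Shibata reduction of an α-substituted enone; the catalyst treats the alkenyl carbon C14 as the large group and the C16 methylene as the small one, which for the (S)-catalyst means hydride delivery to the α face and the (15R), that is 15β, alcohol. Reagent control is chosen because both faces of C15 carry 1,3-related substituents and the substrate bias is not obvious.

Step 19
Reactants: 30 pentacyclic 8(14)-en-15β-ol; 31 (bromomethyl)chlorodimethylsilane
Product: 32 15β-(bromomethyl)dimethylsilyl ether of the 8(14)-ene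
Conditions: Et3N, DMAP (cat.), CH2Cl2, 0 °C
Reagents that add atoms: none
Why: Silylation of a secondary alcohol with a reactive chlorosilane; the product is used promptly because the Si–O bond is hydrolytically labile.

Step 20
Reactants: 32 15β-(bromomethyl)dimethylsilyl ether of the 8(14)-ene
Product: 33 14β,15β-fused 1-oxa-2-silacyclopentane (8α-H)
Conditions: Bu3SnH (1.3 equiv, syringe pump), AIBN (cat.), benzene, 80 °C, 0.01 M
Reagents that add atoms: none
Why: The stannyl radical abstracts bromine to give a primary α-silyl radical, which adds to C14 of the tetrasubstituted C8=C14 alkene, and the tertiary C8 radical then takes hydrogen from Bu3SnH. The closest known reaction is the radical cyclisation of (bromomethyl)dimethylsilyl ethers of allylic alcohols, which after protodesilylation amounts to a hydromethylation. The one ring closed is the five-membered ring C14–C15–O–Si–CH2, formed in the 5-exo-trig mode and necessarily cis-fused to ring D. The new C14 stereocentre is controlled by the 15β-oxygen: allylic strain with C7 turns the C15–O bond out of the alkene plane, the three-atom tether can reach only the β lobe at C14, and the carbon is therefore delivered syn to the C9 methyl and anti to the C13 methyl whatever their steric demand. The new C8 stereocentre should be α-H, because after cyclisation both neighbours (C9 and C14) carry axial β-carbon substituents; it becomes trigonal again in step 25. The step needs 5-exo attack at C14 in preference to 6-endo attack at C8, which is secured by the smaller ring and by the C9 β-methyl directly beside C8. It also needs cyclisation to outrun direct reduction of the first radical, which is secured by slow addition of the stannane at high dilution. The aryl fluorides and the ketal do not react with stannyl radicals.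

Step 21
Reactants: 33 14β,15β-fused 1-oxa-2-silacyclopentane
Product: 34 14β-methyl-15β-ol (8α-H)
Conditions: Bu4NF, DMF, 80 °C; then H2O
Reagents that add atoms: none
Why: Fluoride opens the Si–O bond and the neighbouring alkoxide assists cleavage of the primary C–Si bond (alkoxide-assisted protodesilylation), leaving the C14 methyl and the free alcohol.

Step 22
Reactants: 34 14β-methyl-15β-ol
Product: 35 15β-O-(methylsulfanyl)thiocarbonyl derivative (xanthate)
Conditions: NaH, imidazole (cat.), THF; CS2; then MeI, 0 to 25 °C
Reagents that add atoms: carbon disulfide, S=C=S; iodomethane, CI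
Why: Xanthate formation from a secondary alkoxide; the arene fluorines are still unactivated.

Step 23
Reactants: 35 xanthate
Product: 36 15-deoxy pentacycle (C6 methylene; 21-ketal)
Conditions: Bu3SnH, AIBN, toluene, 110 °C
Reagents that add atoms: none
Why: Barton–McCombie deoxygenation; the secondary C15 radical has no pathway other than hydrogen abstraction.

Step 24
Reactants: 36 15-deoxy pentacycle
Product: 37 6-oxo pentacycle
Conditions: CrO3 (5 mol%), 70% aq. tBuOOH, CH2Cl2, 25 °C
Reagents that add atoms: tert-butyl hydroperoxide, CC(C)(C)OO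
Why: Chromium-catalysed benzylic oxidation; C6 is the only secondary benzylic position, and the near-neutral medium spares the ketal.

Step 25
Reactants: 37 6-oxo pentacycle
Product: 39 6-oxo-7-ene pentacycle (2,3-difluoroarene; 21-ketal), via trimethylsilyl enol ether 38 (not isolated)
Conditions: LiN(SiMe3)2, Me3SiCl, THF, −78 °C; then Pd(OAc)2, MeCN/DMSO, 25 °C
Reagents that add atoms: none
Why: Saegusa–Ito dehydrogenation; C7 is the only enolisable position and the C8 hydrogen is lost in the β-hydride elimination. The bulky amide base does not attack the now activated C2 fluorine at −78 °C.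

### Fragment 3: guaiane diol 54

Step 26
Reactants: 40 (R)-carvone
Product: 41 trimethyl{[(5R)-2-methyl-5-(prop-1-en-2-yl)cyclohex-1-en-1-yl]oxy}silane
Conditions: LiBH(sec-Bu)3, THF, −78 °C; then Me3SiCl, Et3N
Reagents that add atoms: chlorotrimethylsilane, C[Si](C)(C)Cl
Why: Conjugate hydride reduction of the enone and O-silylation of the regiodefined enolate.

Step 27
Reactants: 41 trimethyl{[(5R)-2-methyl-5-(prop-1-en-2-yl)cyclohex-1-en-1-yl]oxy}silane
Product: 42 1-methyl-4-(prop-1-en-2-yl)-6-(trimethylsilyloxy)bicyclo[4.1.0]heptane (cyclopropane diastereomers)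
Conditions: Et2Zn, CH2I2, CH2Cl2, 0 °C
Reagents that add atoms: diiodomethane, ICI
Why: Furukawa–Simmons–Smith cyclopropanation; the electron-rich enol ether reacts before the isopropenyl group, and the new centres are lost in the next step.

Step 28
Reactants: 42 1-methyl-4-(prop-1-en-2-yl)-6-(trimethylsilyloxy)bicyclo[4.1.0]heptane
Product: 44 (6R)-3-methyl-6-(prop-1-en-2-yl)cyclohept-2-en-1-one, via chloro ketone 43 (not isolated)
Conditions: FeCl3, DMF, 0 °C; then NaOAc, MeOH, 65 °C
Reagents that add atoms: none
Why: Ito–Saegusa ring expansion; oxidative cleavage of the internal cyclopropane bond gives the β-chloro cycloheptanone, which eliminates to the conjugated enone. The carbonyl carbon becomes C5′ and the methyl-bearing carbon C10′.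

Step 29
Reactants: 44 (6R)-3-methyl-6-(prop-1-en-2-yl)cyclohept-2-en-1-one
Product: 46 2-[dimethyl(phenyl)silyloxy]-cis-3-methyl-6-(prop-1-en-2-yl)cycloheptan-1-one (C2 epimers), via silyl enol ether 45 (not isolated)
Conditions: CuCl (5 mol%), NaOtBu (5 mol%), (S)-p-tol-BINAP (5 mol%), PhMe2SiH, toluene, 0 °C; filtration; then mCPBA (1.0 equiv), NaHCO3, CH2Cl2, −20 to 0 °C
Reagents that add atoms: dimethyl(phenyl)silane, C[SiH](C)c1ccccc1; 3-chloroperbenzoic acid, OOC(=O)c1cccc(Cl)c1
Why: Ligand-controlled copper hydride conjugate reduction sets C10′ cis to the remote isopropenyl group and gives the enol silane regiospecifically. Rubottom oxidation of that electron-rich double bond, which reacts before the isopropenyl group, then places a silyloxy group on C1′ by 1,4-silyl shift; its configuration does not matter.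

Step 30
Reactants: 46 2-[dimethyl(phenyl)silyloxy]-cis-3-methyl-6-(prop-1-en-2-yl)cycloheptan-1-one
Product: 48 cis-7-methyl-10-(prop-1-en-2-yl)-1,4-dioxaspiro[4.6]undecan-6-ol (C6 epimers), via silyloxy ketal 47 (not isolated)
Conditions: (Me3SiOCH2)2, Me3SiOTf (cat.), CH2Cl2, −78 to −20 °C; then K2CO3, MeOH, 25 °C
Reagents that add atoms: 1,2-bis(trimethylsilyloxy)ethane, C[Si](C)(C)OCCO[Si](C)(C)C
Why: Noyori ketalisation at low temperature, followed by methanolysis of the labile silyl ether. The oxygen on C1′ stays silylated while the ketal forms, so the ketol cannot isomerise and scramble C10′.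

Step 31
Reactants: 48 cis-7-methyl-10-(prop-1-en-2-yl)-1,4-dioxaspiro[4.6]undecan-6-ol
Product: 49 cis-7-methyl-10-(prop-1-en-2-yl)-1,4-dioxaspiro[4.6]undecan-6-one (C1′ ketone; C5′ ketal)
Conditions: Dess–Martin periodinane, NaHCO3, CH2Cl2, 25 °C
Reagents that add atoms: none
Why: Buffered Dess–Martin oxidation of the secondary alcohol; the α-methyl centre C10′ is not enolised. The carbonyl has thereby been moved from C5′ to C1′.

Step 32
Reactants: 49 cis-7-methyl-10-(prop-1-en-2-yl)-1,4-dioxaspiro[4.6]undecan-6-one
Product: 50 1′-allyl-1′-hydroxy ketal (hydroxyl cis to the C10′ methyl)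
Conditions: CH2=CHCH2MgBr, CeCl3, THF, −78 °C
Reagents that add atoms: allylmagnesium bromide, C=CC[Mg]Br
Why: Organocerium-mediated Grignard addition to a 2-methylcycloalkanone; the nucleophile enters anti to the adjacent methyl, leaving the hydroxyl cis to it, and the symmetric ketal exerts no facial bias.

Step 33
Reactants: 50 1′-allyl-1′-hydroxy ketal
Product: 51 2-allyl-2-hydroxy-3-methyl-6-(prop-1-en-2-yl)cycloheptan-1-one (C5′ ketone)
Conditions: PPTS, acetone/H2O, 50 °C
Reagents that add atoms: water, O
Why: Mild acid-catalysed ketal hydrolysis; the tertiary homoallylic alcohol is stable to these conditions.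

Step 34
Reactants: 51 2-allyl-2-hydroxy-3-methyl-6-(prop-1-en-2-yl)cycloheptan-1-one
Product: 52 2-allyl-2-(tert-butyldimethylsilyloxy)-3-methyl-6-(prop-1-en-2-yl)cycloheptan-1-one
Conditions: tBuMe2SiOTf, 2,6-lutidine, CH2Cl2, 0 °C
Reagents that add atoms: tert-butyldimethylsilyl triflate, CC(C)(C)[Si](C)(C)OS(=O)(=O)C(F)(F)F
Why: Silylation of a tertiary alcohol with the silyl triflate; the non-chelating silyloxy group is needed to steer the next addition.

Step 35
Reactants: 52 2-allyl-2-(tert-butyldimethylsilyloxy)-3-methyl-6-(prop-1-en-2-yl)cycloheptan-1-one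
Product: 53 1′-allyl-5′-isopropenyl diol mono(silyl ether) (C5′ hydroxyl cis to the C1′ silyloxy group)
Conditions: CH2=C(CH3)MgBr, CeCl3, THF, −78 °C
Reagents that add atoms: isopropenylmagnesium bromide, CC(=C)[Mg]Br
Why: Organocerium addition to an α-silyloxy ketone under non-chelating conditions (polar Felkin–Anh model); the nucleophile enters anti to the silyloxy group, so the two carbon chains end up cis and the two oxygens cis.

Step 36
Reactants: 53 1′-allyl-5′-isopropenyl diol mono(silyl ether)
Product: 54 1′-(tert-butyldimethylsilyloxy)guaia-3′,11′-dien-5′-ol (O1′, O5′, C10′ methyl and C7′ isopropenyl on one face)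
Conditions: second-generation Grubbs catalyst RuCl2(H2IMes)(PCy3)(=CHPh) (5 mol%), CH2Cl2, 40 °C
Reagents that add atoms: none
Why: Ring-closing metathesis of the allyl and isopropenyl groups to the trisubstituted cyclopentene; only the cis isomer can close, and the remote isopropenyl group on C7′ cannot form a small ring.

### Dioxane annulation

Step 37
Reactants: 39 6-oxo-7-ene pentacycle; 54 1′-(tert-butyldimethylsilyloxy)guaia-3′,11′-dien-5′-ol
Product: 55 C2 aryl ether of the guaiane C5′ oxygen (C3 fluorine and C1′ silyl ether retained)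
Conditions: KN(SiMe3)2 (1.05 equiv on 54), THF, −78 °C; then 39, −78 to 0 °C
Reagents that add atoms: none
Why: Nucleophilic aromatic substitution by a tertiary alkoxide; only the C2 fluorine is para to the C6 carbonyl and the enone has no enolisable proton. The low temperature is meant to keep the silyl group from migrating between the two oxygens.

Step 38
Reactants: 55 C2 aryl ether of the guaiane C5′ oxygen
Product: 57 21-ethylene ketal of the target, via free tertiary alcohol 56 (not isolated)
Conditions: Bu4NF, DMF, 25 to 90 °C
Reagents that add atoms: none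
Why: Fluoride removes the silyl group and the C1′ alkoxide displaces the adjacent C3 fluorine in an intramolecular nucleophilic aromatic substitution that closes the six-membered dioxane. The configuration of both ether carbons is already fixed in 54, and the fluoride set free sustains the desilylation.

Step 39
Reactants: 57 21-ethylene ketal of the target
Product: 58 CNP0405270.2
Conditions: PPTS, acetone/H2O, 45 °C
Reagents that add atoms: water, O
Why: Mild acid-catalysed hydrolysis of the hindered dioxolane. The C5′ ether oxygen is conjugated through the arene to the C6 carbonyl and so is weakly basic, and ionisation at C5′ would place a cation beside the C1′ oxygen, so the allylic aryl ether should survive. The 20β-methyl is the configuration set in step 10 and is not expected to change under these conditions.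

## Compound list

1 | 6-bromo-2,3-difluorotoluene | Cc1c(Br)ccc(F)c1F | starting material
2 | (4-ethoxy-4-oxobutyl)zinc bromide | CCOC(=O)CCC[Zn]Br | starting material
3 | ethyl 4-(3,4-difluoro-2-methylphenyl)butanoate | CCOC(=O)CCCc1ccc(F)c(F)c1C | intermediate
4 | 4-(3,4-difluoro-2-methylphenyl)butanoic acid | OC(=O)CCCc1ccc(F)c(F)c1C | intermediate
5 | 6,7-difluoro-5-methyl-3,4-dihydronaphthalen-1(2H)-one | Cc1c(F)c(F)cc2C(=O)CCCc12 | intermediate
6 | 6,7-difluoro-1,5-dimethyl-1,2,3,4-tetrahydronaphthalen-1-ol (racemic; not isolated) | Cc1c(F)c(F)cc2c1CCCC2(C)O | intermediate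
7 | 6,7-difluoro-4,8-dimethyl-1,2-dihydronaphthalene | CC1=CCCc2c(C)c(F)c(F)cc12 | intermediate
8 | 3,4-epoxide of 7 (racemic; not isolated) | CC12OC1CCc1c(C)c(F)c(F)cc12 | intermediate
9 | 6,7-difluoro-1,5-dimethyl-3,4-dihydronaphthalen-2(1H)-one (racemic) | CC1C(=O)CCc2c(C)c(F)c(F)cc12 | intermediate
10 | 3-ethoxycyclohex-2-en-1-one | CCOC1=CC(=O)CCC1 | starting material
11 | 2-(2-bromoethyl)-2-methyl-1,3-dioxolane | CC1(CCBr)OCCO1 | starting material
12 | 3-ethoxy-6-[2-(2-methyl-1,3-dioxolan-2-yl)ethyl]cyclohex-2-en-1-one (racemic) | CCOC1=CC(=O)C(CCC2(C)OCCO2)CC1 | intermediate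
13 | 3-ethoxy-1-methyl-6-[2-(2-methyl-1,3-dioxolan-2-yl)ethyl]cyclohex-2-en-1-ol (not isolated) | CCOC1=CC(C)(O)C(CCC2(C)OCCO2)CC1 | intermediate
14 | 3-methyl-4-(3-oxobutyl)cyclohex-2-en-1-one (racemic) | CC(=O)CCC1CCC(=O)C=C1C | intermediate
15 | cis-8a-methyl-4,4a,5,6,8,8a-hexahydronaphthalene-2,7(1H,3H)-dione (meso) | O=C1CC[C@@H]2CCC(=O)C[C@]2(C)C1 | intermediate
16 | mono(trimethylsilyl) enol ether of 15 (C14=C15–OSiMe3; not isolated) | C[Si](C)(C)OC1=CC[C@@H]2CCC(=O)C[C@]2(C)C1 | intermediate
17 | ring D/E enedione (C13=C14–C15=O; C21=O; 17β-methyl; 18β-H) | O=C1C=C[C@@H]2CCC(=O)C[C@]2(C)C1 | intermediate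
18 | 20β-methyl ring D/E enedione | O=C1C=C[C@@H]2C[C@@H](C)C(=O)C[C@]2(C)C1 | intermediate
19 | 21,21-ethylenedioxy-20β-methyl ring D/E enone | O=C1C=C[C@@H]2C[C@@H](C)C3(OCCO3)C[C@]2(C)C1 | intermediate
20 | trimethylsilyl enol ether of the 13-methyl ketone (C13 epimers; not isolated) | C[Si](C)(C)OC1=CC(C)[C@@H]2C[C@@H](C)C3(OCCO3)C[C@]2(C)C1 | intermediate
21 | 13-methyl ring D/E enone (C13=C14–C15=O; 21-ketal) | O=C1C=C(C)[C@@H]2C[C@@H](C)C3(OCCO3)C[C@]2(C)C1 | intermediate
22 | trimethylsilyl enol ether of 23 (not isolated) | C[Si](C)(C)OC1=C[C@@](C)(C=C)[C@@H]2C[C@@H](C)C3(OCCO3)C[C@]2(C)C1 | intermediate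
23 | 13α-methyl-13β-vinyl ring D/E ketone | O=C1C[C@@](C)(C=C)[C@@H]2C[C@@H](C)C3(OCCO3)C[C@]2(C)C1 | intermediate
24 | B-alkyl-9-borabicyclo[3.3.1]nonane from 23 (boron on the terminal carbon of the C13 side chain; not isolated) | O=C1C[C@@](C)(CCB5C6CCCC5CCC6)[C@@H]2C[C@@H](C)C3(OCCO3)C[C@]2(C)C1 | intermediate
25 | 13β-(2-hydroxyethyl)-13α-methyl ring D/E ketone | O=C1C[C@@](C)(CCO)[C@@H]2C[C@@H](C)C3(OCCO3)C[C@]2(C)C1 | intermediate
26 | 13β-(2-iodoethyl)-13α-methyl ring D/E ketone | O=C1C[C@@](C)(CCI)[C@@H]2C[C@@H](C)C3(OCCO3)C[C@]2(C)C1 | intermediate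
27 | (9S)-8,15-diketone (rings A/B joined to rings D/E through C11–C12) | Fc1cc2c(c(C)c1F)CCC(=O)[C@@]2(C)CC[C@]3(C)CC(=O)C[C@@]4(C)CC5(OCCO5)[C@H](C)C[C@H]43 | intermediate
28 | 8-hydroxy-15-ketone aldol adduct (C8 and C14 unassigned; not isolated) | Fc1cc2c(c(C)c1F)CCC1(O)C3C(=O)C[C@@]4(C)CC5(OCCO5)[C@H](C)C[C@H]4[C@]3(C)CC[C@]12C | intermediate
29 | pentacyclic 8(14)-en-15-one (2,3-difluoro; 21-ketal) | Fc1cc2c(c(C)c1F)CCC1=C3C(=O)C[C@@]4(C)CC5(OCCO5)[C@H](C)C[C@H]4[C@]3(C)CC[C@]12C | intermediate
30 | pentacyclic 8(14)-en-15β-ol ((15R)) | Fc1cc2c(c(C)c1F)CCC1=C3[C@H](O)C[C@@]4(C)CC5(OCCO5)[C@H](C)C[C@H]4[C@]3(C)CC[C@]12C | intermediate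
31 | (bromomethyl)chlorodimethylsilane | C[Si](C)(Cl)CBr | starting material
32 | 15β-(bromomethyl)dimethylsilyl ether of the 8(14)-ene (key-step precursor) | Fc1cc2c(c(C)c1F)CCC1=C3[C@H](O[Si](C)(C)CBr)C[C@@]4(C)CC5(OCCO5)[C@H](C)C[C@H]4[C@]3(C)CC[C@]12C | intermediate
33 | 14β,15β-fused 1-oxa-2-silacyclopentane, 8α-H (key-step product) | Fc1cc2c(c(C)c1F)CC[C@@H]1[C@@]3(C[Si](C)(C)O6)[C@H]6C[C@@]4(C)CC5(OCCO5)[C@H](C)C[C@H]4[C@]3(C)CC[C@]12C | intermediate
34 | 14β-methyl-15β-ol, 8α-H | Fc1cc2c(c(C)c1F)CC[C@@H]1[C@@]3(C)[C@H](O)C[C@@]4(C)CC5(OCCO5)[C@H](C)C[C@H]4[C@]3(C)CC[C@]12C | intermediate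
35 | 15β-xanthate (O-alkyl S-methyl dithiocarbonate) | Fc1cc2c(c(C)c1F)CC[C@@H]1[C@@]3(C)[C@H](OC(=S)SC)C[C@@]4(C)CC5(OCCO5)[C@H](C)C[C@H]4[C@]3(C)CC[C@]12C | intermediate
36 | 15-deoxy pentacycle (C6 methylene) | Fc1cc2c(c(C)c1F)CC[C@@H]1[C@@]3(C)CC[C@@]4(C)CC5(OCCO5)[C@H](C)C[C@H]4[C@]3(C)CC[C@]12C | intermediate
37 | 6-oxo pentacycle | Fc1cc2c(c(C)c1F)C(=O)C[C@@H]1[C@@]3(C)CC[C@@]4(C)CC5(OCCO5)[C@H](C)C[C@H]4[C@]3(C)CC[C@]12C | intermediate
38 | C6 trimethylsilyl enol ether (C6=C7; not isolated) | Fc1cc2c(c(C)c1F)C(O[Si](C)(C)C)=C[C@@H]1[C@@]3(C)CC[C@@]4(C)CC5(OCCO5)[C@H](C)C[C@H]4[C@]3(C)CC[C@]12C | intermediate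
39 | 6-oxo-7-ene pentacycle (2,3-difluoro; 21-ketal) | Fc1cc2c(c(C)c1F)C(=O)C=C1[C@@]3(C)CC[C@@]4(C)CC5(OCCO5)[C@H](C)C[C@H]4[C@]3(C)CC[C@]12C | intermediate
40 | (R)-carvone | CC1=CC[C@H](CC1=O)C(C)=C | starting material
41 | trimethyl{[(5R)-2-methyl-5-(prop-1-en-2-yl)cyclohex-1-en-1-yl]oxy}silane | C=C(C)[C@@H]1CCC(C)=C(O[Si](C)(C)C)C1 | intermediate
42 | 1-methyl-4-(prop-1-en-2-yl)-6-(trimethylsilyloxy)bicyclo[4.1.0]heptane (cyclopropane diastereomers) | C=C(C)[C@@H]1CCC2(C)CC2(O[Si](C)(C)C)C1 | intermediate
43 | 3-chloro-3-methyl-6-(prop-1-en-2-yl)cycloheptan-1-one (not isolated) | C=C(C)[C@@H]1CCC(C)(Cl)CC(=O)C1 | intermediate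
44 | (6R)-3-methyl-6-(prop-1-en-2-yl)cyclohept-2-en-1-one | C=C(C)[C@@H]1CCC(C)=CC(=O)C1 | intermediate
45 | dimethyl(phenyl)silyl enol ether of cis-3-methyl-6-(prop-1-en-2-yl)cycloheptanone (C1=C2; not isolated) | C=C(C)[C@@H]1CC[C@H](C)C=C(O[Si](C)(C)c2ccccc2)C1 | intermediate
46 | 2-[dimethyl(phenyl)silyloxy]-cis-3-methyl-6-(prop-1-en-2-yl)cycloheptan-1-one (C2 epimers) | C=C(C)[C@@H]1CC[C@H](C)C(O[Si](C)(C)c2ccccc2)C(=O)C1 | intermediate
47 | 6-[dimethyl(phenyl)silyloxy]-cis-7-methyl-10-(prop-1-en-2-yl)-1,4-dioxaspiro[4.6]undecane (C6 epimers; not isolated) | C=C(C)[C@@H]1CC[C@H](C)C(O[Si](C)(C)c2ccccc2)C2(OCCO2)C1 | intermediate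
48 | cis-7-methyl-10-(prop-1-en-2-yl)-1,4-dioxaspiro[4.6]undecan-6-ol (C6 epimers) | C=C(C)[C@@H]1CC[C@H](C)C(O)C2(OCCO2)C1 | intermediate
49 | cis-7-methyl-10-(prop-1-en-2-yl)-1,4-dioxaspiro[4.6]undecan-6-one | C=C(C)[C@@H]1CC[C@H](C)C(=O)C2(OCCO2)C1 | intermediate
50 | 6-allyl-6-hydroxy ketal (hydroxyl cis to the adjacent methyl) | C=C(C)[C@@H]1CC[C@H](C)[C@@](O)(CC=C)C2(OCCO2)C1 | intermediate
51 | 2-allyl-2-hydroxy-3-methyl-6-(prop-1-en-2-yl)cycloheptan-1-one | C=C(C)[C@@H]1CC[C@H](C)[C@@](O)(CC=C)C(=O)C1 | intermediate
52 | 2-allyl-2-(tert-butyldimethylsilyloxy)-3-methyl-6-(prop-1-en-2-yl)cycloheptan-1-one | C=C(C)[C@@H]1CC[C@H](C)[C@@](O[Si](C)(C)C(C)(C)C)(CC=C)C(=O)C1 | intermediate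
53 | 2-allyl-2-(tert-butyldimethylsilyloxy)-1-isopropenyl-3-methyl-6-(prop-1-en-2-yl)cycloheptan-1-ol (oxygens cis) | C=C(C)[C@@H]1CC[C@H](C)[C@@](O[Si](C)(C)C(C)(C)C)(CC=C)[C@@](O)(C(C)=C)C1 | intermediate
54 | 1′-(tert-butyldimethylsilyloxy)guaia-3′,11′-dien-5′-ol | C=C(C)[C@@H]1CC[C@H](C)[C@@]2(O[Si](C)(C)C(C)(C)C)CC=C(C)[C@]2(C1)O | intermediate
55 | C2 aryl ether of 54 with 39 (C3–F; C1′–OSi; 21-ketal) | C=C(C)[C@@H]1CC[C@H](C)[C@@]2(O[Si](C)(C)C(C)(C)C)CC=C(C)[C@]2(C1)Oc1cc2c(c(C)c1F)C(=O)C=C1[C@@]2(C)CC[C@@]2(C)[C@@H]3C[C@@H](C)C4(OCCO4)C[C@]3(C)CC[C@]12C | intermediate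
56 | desilylated C1′ alcohol of 55 (not isolated) | C=C(C)[C@@H]1CC[C@H](C)[C@@]2(O)CC=C(C)[C@]2(C1)Oc1cc2c(c(C)c1F)C(=O)C=C1[C@@]2(C)CC[C@@]2(C)[C@@H]3C[C@@H](C)C4(OCCO4)C[C@]3(C)CC[C@]12C | intermediate
57 | 21-ethylene ketal of the target | C=C(C)[C@@H]1CC[C@H](C)[C@@]23CC=C(C)[C@]2(C1)Oc1cc2c(c(C)c1O3)C(=O)C=C1[C@@]2(C)CC[C@@]2(C)[C@@H]3C[C@@H](C)C4(OCCO4)C[C@]3(C)CC[C@]12C | intermediate
58 | CNP0405270.2 | C=C(C)[C@@H]1CC[C@H](C)[C@@]23CC=C(C)[C@]2(C1)Oc1cc2c(c(C)c1O3)C(=O)C=C1[C@@]2(C)CC[C@@]2(C)[C@@H]3C[C@@H](C)C(=O)C[C@]3(C)CC[C@]12C | target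

## Step count and least certain steps

Total: 39 steps. Longest linear sequence: 23 steps (steps 6–25 and 37–39).

**Step 20 (key step).** The radical may close in the 6-endo mode at C8, or be reduced before it cyclises, because both alkene carbons are fully substituted and addition to C14 builds a quaternary centre next to quaternary C13. Fallback: starting from 29, the C14 methyl would be introduced by enolate chemistry. The extended enolate (KOtBu, tBuOH, deprotonation at C7) would be methylated with MeI at its α-carbon C14 to give the 14β-methyl-7-en-15-one F1. Here the face would rest on the substrate alone (attack anti to the adjacent C13 methyl is wanted), which is why this is not the main route. LiAlH4 would reduce the ketone to the 15-alcohol F2, NaH/CS2/MeI would give the xanthate F3, and Barton–McCombie reduction at high Bu3SnH concentration (to outrun a 1,2-vinyl shift of the homoallylic radical) would give the 15-deoxy-7-ene F4. Oxidation of its doubly activated C6 methylene (CrO3 cat., tBuOOH) would rejoin the route at 39.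

**Step 38.** Once the C1′ alkoxide is free it may attack the activated C2 position in place of the unactivated C3 position, so that the aryl group migrates between the two oxygens (Smiles rearrangement) and ring closure then takes place with the opposite regiochemistry; migration of the silyl group between the two oxygens in step 37 would erode the regiochemistry in the same way. Fallback: starting from 55, the C6 carbonyl would first be reduced (NaBH4, CeCl3, MeOH) to the allylic alcohol F5, which removes the activation of C2 and with it the migration pathway. Bu4NF in THF would then give the diol F6, and KN(SiMe3)2 with 18-crown-6 in toluene at 100 °C would close the dioxane at C3 to the dioxane alcohol F7. MnO2 would restore the enone and rejoin the route at 57.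

**Step 16.** The catalyst may fail to control the face of a bulky, unactivated electrophile, and the slow alkylation may let the iodide be consumed by elimination or by the enolate of its own C15 ketone. Fallback: starting from 9 and 26, the potassium enolate (KOtBu, tBuOH/THF) would be alkylated without chiral control. Because 26 is a single enantiomer, 27 and its C9 epimer F8 are diastereomers and would be separated by chromatography, the route continuing from 27.

**Step 9.** The chiral base may discriminate poorly between the two enantiotopic rings, or deprotonate both, so that the enantiomeric purity of the whole ring D/E fragment is low. Fallback: starting from 15, an achiral base (LiN(iPr)2, Me3SiCl) and Pd(OAc)2 would give 17 as the racemate, that is 16 and 17 together with the enantiomeric enol ether F9 and the enantiomeric enedione F10. The enantiomers of the enedione would be separated by chromatography on a chiral stationary phase. F10 would be hydrogenated (H2, palladium on carbon) back to meso 15 and recycled, and the route continues from 17.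

**Step 13.** The vinyl group may enter from the α face, or from both faces, because the preferred conformer of the cis-fused bicycle is not certain; the C13 configuration would then be wrong or mixed. Fallback: starting from 19, the order of the two conjugate additions would be reversed. CH2=CHMgBr with CuBr·SMe2 and Me3SiCl would give the trimethylsilyl enol ether F11, and Pd(OAc)2 would dehydrogenate it to the 13-vinyl dienone F12. MeCu·BF3, chosen for 1,4- over 1,6-addition, would then bring in the methyl group on the face that the vinyl group took before, so that the vinyl group is left β; this returns the route to 23.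

**Step 18.** Coordination of the hindered C15 ketone to the oxazaborolidine may be slow, leaving the reduction to uncatalysed borane and to the substrate's own facial bias, or catalyst and substrate may be mismatched. Fallback: starting from 29, a substrate-controlled Luche reduction (NaBH4, CeCl3, MeOH) would be used. Should it deliver the 15α-alcohol F13, a Mitsunobu reaction (4-nitrobenzoic acid, PPh3, diisopropyl azodicarboxylate) would invert C15 to the 15β-ester F14, and K2CO3 in methanol would release 30.

## Further compounds

F1 | step 20 | 14β-methyl-7-en-15-one (2,3-difluoro; 21-ketal) | Fc1cc2c(c(C)c1F)CC=C1[C@@]3(C)C(=O)C[C@@]4(C)CC5(OCCO5)[C@H](C)C[C@H]4[C@]3(C)CC[C@]12C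
F2 | step 20 | 14β-methyl-7-en-15-ol (C15 epimers) | Fc1cc2c(c(C)c1F)CC=C1[C@@]3(C)C(O)C[C@@]4(C)CC5(OCCO5)[C@H](C)C[C@H]4[C@]3(C)CC[C@]12C
F3 | step 20 | 15-xanthate of F2 (C15 epimers) | Fc1cc2c(c(C)c1F)CC=C1[C@@]3(C)C(OC(=S)SC)C[C@@]4(C)CC5(OCCO5)[C@H](C)C[C@H]4[C@]3(C)CC[C@]12C
F4 | step 20 | 15-deoxy-14β-methyl-7-ene (C6 methylene) | Fc1cc2c(c(C)c1F)CC=C1[C@@]3(C)CC[C@@]4(C)CC5(OCCO5)[C@H](C)C[C@H]4[C@]3(C)CC[C@]12C
F5 | step 38 | 6-hydroxy-7-ene derivative of 55 (C6 epimers) | C=C(C)[C@@H]1CC[C@H](C)[C@@]2(O[Si](C)(C)C(C)(C)C)CC=C(C)[C@]2(C1)Oc1cc2c(c(C)c1F)C(O)C=C1[C@@]2(C)CC[C@@]2(C)[C@@H]3C[C@@H](C)C4(OCCO4)C[C@]3(C)CC[C@]12C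
F6 | step 38 | desilylated diol of F5 (C6 epimers) | C=C(C)[C@@H]1CC[C@H](C)[C@@]2(O)CC=C(C)[C@]2(C1)Oc1cc2c(c(C)c1F)C(O)C=C1[C@@]2(C)CC[C@@]2(C)[C@@H]3C[C@@H](C)C4(OCCO4)C[C@]3(C)CC[C@]12C
F7 | step 38 | 6-hydroxy-7-ene derivative of 57 (C6 epimers) | C=C(C)[C@@H]1CC[C@H](C)[C@@]23CC=C(C)[C@]2(C1)Oc1cc2c(c(C)c1O3)C(O)C=C1[C@@]2(C)CC[C@@]2(C)[C@@H]3C[C@@H](C)C4(OCCO4)C[C@]3(C)CC[C@]12C
F8 | step 16 | (9R) epimer of 27 | Fc1cc2c(c(C)c1F)CCC(=O)[C@]2(C)CC[C@]3(C)CC(=O)C[C@@]4(C)CC5(OCCO5)[C@H](C)C[C@H]43
F9 | step 9 | enantiomer of 16 | C[Si](C)(C)OC1=CC[C@H]2CCC(=O)C[C@@]2(C)C1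
F10 | step 9 | enantiomer of 17 | O=C1C=C[C@H]2CCC(=O)C[C@@]2(C)C1
F11 | step 13 | trimethylsilyl enol ether of the 13-vinyl ketone (C13 epimers) | C[Si](C)(C)OC1=CC(C=C)[C@@H]2C[C@@H](C)C3(OCCO3)C[C@]2(C)C1
F12 | step 13 | 13-vinyl ring D/E dienone (21-ketal) | O=C1C=C(C=C)[C@@H]2C[C@@H](C)C3(OCCO3)C[C@]2(C)C1
F13 | step 18 | pentacyclic 8(14)-en-15α-ol | Fc1cc2c(c(C)c1F)CCC1=C3[C@@H](O)C[C@@]4(C)CC5(OCCO5)[C@H](C)C[C@H]4[C@]3(C)CC[C@]12C
F14 | step 18 | 15β-(4-nitrobenzoate) of 30 | Fc1cc2c(c(C)c1F)CCC1=C3[C@H](OC(=O)c6ccc(cc6)[N+](=O)[O-])C[C@@]4(C)CC5(OCCO5)[C@H](C)C[C@H]4[C@]3(C)CC[C@]12C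
A1 | alternative 1 | tetrahydro-arene Diels–Alder adduct | C=C(C)[C@@H]1CC[C@H](C)[C@@]23CC=C(C)[C@]2(C1)OC(C[C@@H]45)=C(O3)[C@@H](C)[C@H]4C(=O)C=C1[C@@]5(C)CC[C@@]2(C)[C@@H]3C[C@@H](C)C(=O)C[C@]3(C)CC[C@]12C
A2 | alternative 1 | guaiane-fused 2-methylidene-3-ethylidene-1,4-dioxane (ethylidene geometry open) | C=C(C)[C@@H]1CC[C@H](C)[C@@]23CC=C(C)[C@]2(C1)OC(=C)C(=CC)O3
A3 | alternative 1 | rings B–E cyclohexa-2,5-dienone (C5=C10 and C7=C8 beside the C6 ketone; C21 ketone) | O=C1C=C[C@]2(C)CC[C@@]3(C)[C@@H]4C[C@@H](C)C(=O)C[C@]4(C)CC[C@]3(C)C2=C1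
A4 | alternative 2 | pentacyclic catechol dimethyl ether from the cationic tricyclisation | COc1cc2c(c(C)c1OC)CC[C@H]1[C@@]2(C)CC[C@@]2(C)[C@@H]3C=C(C)C4(OCCO4)C[C@]3(C)CC[C@]12C
A5 | alternative 3 | ring D carboxylic acid with C9 vinyl group from the Ireland–Claisen contraction | COc1cc2c(c(C)c1OC)CC=C([C@@]1(C)CC[C@@]3(C)CC4(OCCO4)[C@H](C)C[C@H]3[C@]1(C)C(=O)O)[C@@]2(C)C=C
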